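## The problem

Compound 21 is a 1,7-diarylheptanoid folded into one oxane ring: O1 joins C2, which carries a 4-hydroxy-3-methoxyphenyl group, to C6, which carries the 2-(4-hydroxy-3-methoxyphenyl)ethyl chain, and C4 carries a free hydroxyl (these oxane locants are also used for the corresponding atoms of open-chain intermediates). No ring fusion is involved; seven chain carbons must be assembled between two guaiacol units and one C–O bond closed. The stereocentres are (2S,4S,6S): the C2 and C6 substituents are cis and equatorial, while the C4 hydroxyl is axial and trans to both. C6 is an unactivated alkyl carbinol carbon and must be introduced in absolute terms. C2 is a benzylic ether carbon para to a phenolic oxygen, ionises reversibly and can be set from C6 under thermodynamic control; C4 can be set from both by equatorial hydride delivery to a C4 ketone. The same lability of C2 rules out strong acid, hydrogenolysis and oxidants late in the route. The two phenols must be masked by groups that stand organolithiums, alkoxides in HMPA, hydride and mild acid; aryl triisopropylsilyl ethers are chosen because the tert-butyldimethylsilyl analogues are too easily lost to alkoxide or hydroxide. The enabling feature is the 1,3,5-oxygen pattern: C4 lies between two methylene groups, C3 and C5, each leading to an oxygen-bearing carbon, so C4 can be an acyl dianion equivalent that opens two terminal epoxides. Only one of the two epoxide oxygens can become O1, so the plan must decide which C–O bond is given up.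

## Retrosynthesis

**21 back to 19.** The two aryl O–Si bonds and the C4–H bond are cut, leading through silyl ether 20 to oxanone 19. Carrying an sp3 C4–O centre through the chain assembly would need its own asymmetric operation. From the ketone, the ring conformation does the work: both substituents of 19 are equatorial in one chair, and a bulky hydride attacking equatorially gives the axial alcohol. The forward reduction must show this facial selectivity; 19 has only two stereocentres.

**19 back to 17.** The C4 carbonyl is taken back to the spiro dithioketal 18, and the O1–C2 bond of 18 is cut to give the open-chain alcohol 17.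
- Cutting O1–C6 instead would need displacement with inversion at an unactivated secondary carbon and a defined C2.
- Unveiling the ketone first and closing by elimination and oxa-Michael addition would expose the C6 hydroxyl to β-elimination.
- In 17 no carbonyl is present, so the C6 hydroxyl can only act as a nucleophile and the benzylic C2–O bond is the only one that can ionise.
- It follows that the configuration at C2 in 17 is irrelevant. The aryl oxirane 6 is therefore used as the racemate, which saves a resolution on the most acid-labile fragment.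

The forward closure must ionise C2 only, deliver the 2,6-cis isomer by equilibration and leave the dithioketal intact.

**17 back to 3, 6 and 13.** C3–C4 and C4–C5 are cut, giving silyl dithiane 3, aryl oxirane 6 and arylethyl oxirane 13. Aldol-type cuts at C2–C3 or C5–C6 would build one bond at a time and create the C6 carbinol in the bond-forming step, calling for asymmetric induction there. Here the carbinol carbons are the CH carbons of the epoxides and are not touched. The precursors are three small fragments, only one of which carries a defined stereocentre. The forward reaction must open both epoxides at CH2, keep the silyl migration waiting until the second epoxide is present, and leave the silyl group on the C2 oxygen and the C6 hydroxyl free. Adding 6 first secures the last point.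

**13 back to eugenol.** Epoxide 13 is the slow-reacting enantiomer of racemic 12 in a hydrolytic kinetic resolution. The terminal C–C bond of 12 is cut to aldehyde 11 and a sulfonium ylide methylene. The allyl group of eugenol 7 has three carbons where four are needed between the ring and the terminal epoxide carbon; direct epoxidation of 7 would give an oxirane one carbon short. Silylation (8), anti-Markovnikov hydration (10) and oxidation (11) therefore precede the methylene transfer.

**6 and 3 back to vanillin and 1,3-dithiane.** Oxirane 6 comes from silylated vanillin 5 by the same methylene transfer, and 5 from vanillin 4. Silyl dithiane 3 comes from 1,3-dithiane 1 through its lithio derivative 2.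

## Roads not taken

Alternative 1: The O1–C6 bond is cut and C6 is taken from a propargylic methylene. The precursor is the syn-configured hydroxy alkyne A1, with the C2 benzylic alcohol and the C4 silyl ether in place. Pd(PPh3)4 (zerovalent palladium) with benzoic acid would isomerise the aryl alkyne through an allene to an aryl-substituted π-allylpalladium species. The C2 hydroxyl attacks its alkyl terminus to give the 2,6-cis oxane A2 with an E-styryl group on C6.
- Merits: the closure is catalytic, redox-neutral and atom-economical. The C4 oxygen never passes through a ketone, and no sulfur, HMPA or stoichiometric organolithium relay is needed. In these respects it is better than the chosen plan.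
- Weak points: A1 needs two stereocentres (C2 and C4, syn) set beforehand in a linear chain synthesis, against one asymmetric operation in the chosen plan. The nucleophile is a benzylic alcohol para to a silyloxy group, heated with a carboxylic acid, so ionisation at C2 or dehydration is a real risk. The styryl double bond must afterwards be hydrogenated next to an allylic C6–O and a benzylic C2–O bond, with a hydrogenolysis risk and an extra step.
- Comparison: the chosen plan sets against its merits convergence, a single stereo-defining operation and a ring closure in which ionisation at C2 is used rather than feared.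

Alternative 2: O1–C2 and C5–C6 are cut in a [4+2] sense, giving aldehyde A3 and the 2-silyloxy-4-aryl diene A4. A chiral tridentate Schiff-base CrCl complex (trivalent chromium) would join them in an endo hetero-Diels–Alder reaction to the 2,6-cis dihydropyran A5. A5 is one hydrolysis away from the ketone stage that the chosen plan reaches at 19.
- Merits: both ring bonds and both C2 and C6 centres arise in one catalytic asymmetric step. No resolution discards half of a fragment. The longest line should be about seven steps against ten here. On step count and atom economy this road is clearly better.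
- Weak points: A4 has a single oxygen donor and an aryl group on the terminus that must bond to oxygen, so it is a weak diene towards an unactivated, enolisable aliphatic aldehyde. Aryl-conjugated silyloxydienes can change to a stepwise aldol pathway that erodes both cis selectivity and enantioselectivity. The enantiomeric purity would rest on one catalyst–substrate match at a stage where it cannot easily be upgraded. A4 is also hydrolytically sensitive.
- Comparison: the chosen plan sets predictability against the shorter count. Every C–C bond is an SN2 opening of a terminal epoxide, the absolute configuration comes from a resolution whose outcome is checked before the coupling, and C2 corrects itself.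

Alternative 3: C2–C3 is cut and the benzylic C2–H bond is used. The precursor A6 is a benzylic ether of the C6 carbinol carrying an enol acetate. DDQ would abstract hydride from the benzylic ether CH2 to give an aryl oxocarbenium ion, which the enol acetate attacks through a chair to give the 2,6-cis oxan-4-one A7.
- Merits: ring and ketone arrive together, with no dithioketal to remove and no HMPA. The end game would be the same as here. In avoiding the sulfur chemistry it is better than the chosen plan.
- Weak points: the arylethyl ring is also electron-rich, so its phenol must be masked as an electron-poor pivalate to keep DDQ away from it. This means two kinds of phenol protection and an extra deprotection. A6 still needs the C6 carbinol as a single enantiomer, for instance from an epoxide such as 13 and an acetylide. It also needs etherification of a secondary alcohol with a para-silyloxybenzyl electrophile that is prone to quinone methide formation, and a regioselective enol acetate synthesis. The sequence is linear and about as long as the chosen one, and A7 keeps an oxidisable benzylic ether C–H in the presence of a stoichiometric oxidant.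
- Comparison: the chosen plan offers convergence, one protecting-group type and no oxidant near the guaiacol rings.

Key step: step 9

## Route

Abbreviations: TBS = tert-butyldimethylsilyl; TIPS = triisopropylsilyl; salen = dianion of N,N'-bis(3,5-di-tert-butylsalicylidene)-trans-1,2-cyclohexanediamine.

Assumption: the (S,S) enantiomer of (salen)Co(OAc) is taken to hydrate (R)-configured 2-alkyloxiranes preferentially, as it does for simple alkyl cases, so that 13 is the recovered epoxide.

Step 1
Reactants: 1 1,3-dithiane
Product: 3 2-(tert-butyldimethylsilyl)-1,3-dithiane, via 2-lithio-1,3-dithiane 2 (not isolated)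
Conditions: n-BuLi, THF, −30 °C; then TBSCl, −78 °C to rt
Reagents that add atoms: tert-butyldimethylsilyl chloride, CC(C)(C)[Si](C)(C)Cl
Why: n-BuLi removes the C2 proton of the dithiane and the sulfur-stabilised anion 2 is silylated at carbon (dithiane metalation and C-silylation).

Step 2
Reactants: 4 vanillin
Product: 5 3-methoxy-4-(triisopropylsilyloxy)benzaldehyde
Conditions: TIPSCl, imidazole, DMF, rt
Reagents that add atoms: triisopropylsilyl chloride, CC(C)[Si](Cl)(C(C)C)C(C)C
Why: Imidazole-mediated O-silylation of the phenol; the bulky TIPS ether is chosen because it must later stand ylide, alkoxide in HMPA and borohydride.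

Step 3
Reactants: 5 3-methoxy-4-(triisopropylsilyloxy)benzaldehyde
Product: 6 rac-2-[3-methoxy-4-(triisopropylsilyloxy)phenyl]oxirane
Conditions: Me3SI, n-BuLi, THF, −10 °C; then 5, −10 °C to rt; neutral work-up, filtration through Et3N-deactivated silica
Reagents that add atoms: trimethylsulfonium iodide, C[S+](C)C.[I-]
Why: Corey–Chaykovsky epoxidation: dimethylsulfonium methylide adds to the aldehyde and the betaine closes with loss of Me2S. The para-silyloxy oxirane is acid-labile and is used promptly; no stereocontrol is needed because C2 is re-set in step 10.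

Step 4
Reactants: 7 eugenol
Product: 8 triisopropyl[2-methoxy-4-(prop-2-en-1-yl)phenoxy]silane
Conditions: TIPSCl, imidazole, DMF, rt
Reagents that add atoms: triisopropylsilyl chloride, CC(C)[Si](Cl)(C(C)C)C(C)C
Why: Imidazole-mediated O-silylation of the phenol, as in step 2.

Step 5
Reactants: 8 triisopropyl[2-methoxy-4-(prop-2-en-1-yl)phenoxy]silane
Product: 10 3-[3-methoxy-4-(triisopropylsilyloxy)phenyl]propan-1-ol, via B-alkyl-9-borabicyclononane adduct 9 (not isolated)
Conditions: 9-BBN, THF, 0 °C to rt; then 3 M NaOH, 30% H2O2, 0 °C
Reagents that add atoms: hydrogen peroxide, OO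
Why: Hydroboration–oxidation: bulky 9-BBN places boron on the terminal carbon of the allyl group and alkaline peroxide replaces boron by hydroxyl. Brief treatment at 0 °C should leave the aryl TIPS ether intact.

Step 6
Reactants: 10 3-[3-methoxy-4-(triisopropylsilyloxy)phenyl]propan-1-ol
Product: 11 3-[3-methoxy-4-(triisopropylsilyloxy)phenyl]propanal
Conditions: Dess–Martin periodinane, CH2Cl2, 0 °C to rt
Reagents that add atoms: none
Why: Dess–Martin oxidation of a primary alcohol stops at the aldehyde under near-neutral conditions that do not affect the electron-rich arene or the silyl ether.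

Step 7
Reactants: 11 3-[3-methoxy-4-(triisopropylsilyloxy)phenyl]propanal
Product: 12 rac-2-{2-[3-methoxy-4-(triisopropylsilyloxy)phenyl]ethyl}oxirane
Conditions: Me3SI, n-BuLi, THF, −10 °C; then slow addition of 11, −10 °C to rt
Reagents that add atoms: trimethylsulfonium iodide, C[S+](C)C.[I-]
Why: Corey–Chaykovsky epoxidation; the ylide methylene supplies the fourth carbon that the allyl group of eugenol lacks. Preformed ylide, low temperature and slow addition of the aldehyde limit enolisation.

Step 8
Reactants: 12 rac-2-{2-[3-methoxy-4-(triisopropylsilyloxy)phenyl]ethyl}oxirane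
Product: 13 (2S)-2-{2-[3-methoxy-4-(triisopropylsilyloxy)phenyl]ethyl}oxirane
Conditions: (S,S)-(salen)Co(OAc) (trivalent cobalt, 0.5 mol %), H2O (0.55 equiv), THF, 0 °C to rt
Reagents that add atoms: none
Why: Hydrolytic kinetic resolution: the chiral cobalt complex activates epoxide and water cooperatively and hydrates the (R)-epoxide much faster, so that with 0.55 equiv of water the (S)-epoxide should remain in high enantiomeric purity. This is the only step that introduces absolute configuration (C6).

Step 9
Reactants: 3 2-(tert-butyldimethylsilyl)-1,3-dithiane; 6 rac-2-[3-methoxy-4-(triisopropylsilyloxy)phenyl]oxirane; 13 (2S)-2-{2-[3-methoxy-4-(triisopropylsilyloxy)phenyl]ethyl}oxirane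
Product: 17 (2S)-1-(2-{2-(tert-butyldimethylsilyloxy)-2-[3-methoxy-4-(triisopropylsilyloxy)phenyl]ethyl}-1,3-dithian-2-yl)-4-[3-methoxy-4-(triisopropylsilyloxy)phenyl]butan-2-ol (both epimers at the benzylic silyloxy carbon), via 2-silyl-2-lithio-1,3-dithiane 14 (not isolated), via benzylic lithium alkoxide 15 (not isolated), via Brook-rearranged 2-lithio-1,3-dithiane 16 (not isolated)
Conditions: 3 (1.1 equiv), t-BuLi (1.05 equiv), Et2O, −78 to −45 °C; 6 (1.0 equiv), Et2O, −78 to −25 °C; then 13 (1.1 equiv), HMPA (2 equiv), Et2O, −78 to 0 °C; aq NH4Cl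
Reagents that add atoms: none
Why: t-BuLi removes the C2 proton of 3 in Et2O to give 14, which opens racemic 6 by SN2 attack at its CH2 carbon to give alkoxide 15; in Et2O the lithium alkoxide is a tight ion pair and keeps its C–Si bond. When 13 is added with HMPA, lithium is solvated, the alkoxide oxygen attacks silicon and the TBS group migrates from carbon to oxygen (1,4-Brook rearrangement through a five-membered silicate), driven by the Si–O bond and the sulfur-stabilised carbanion 16. Anion 16 then opens 13 at its CH2 carbon, so C4–C5 follows C3–C4 in the same flask; the closest known reaction type is the solvent-controlled three-component linchpin (anion relay) coupling of a 2-silyl-1,3-dithiane with two different terminal epoxides. No ring is closed. No stereocentre is created under control: C6 arrives unchanged from 13 because its C–O bond is never broken, and C2 is formed as both epimers from racemic 6 on purpose, since step 10 re-sets it. The step needs terminal rather than benzylic opening of 6, which is favoured by the bulk and softness of 14, the absence of any Lewis acid beyond lithium in Et2O, the low temperature and a silyloxy rather than alkoxy para substituent; terminal opening of 13 is the normal course for a monoalkyl oxirane. It also needs the rearrangement to wait for HMPA, since otherwise 16 would consume a second molecule of 6; the ether solvent and exactly one equivalent of 6 secure this. The order of addition places the silyl group on the C2 oxygen and leaves the C6 hydroxyl free, which is the differentiation step 10 requires.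

Step 10
Reactants: 17 (2S)-1-(2-{2-(tert-butyldimethylsilyloxy)-2-[3-methoxy-4-(triisopropylsilyloxy)phenyl]ethyl}-1,3-dithian-2-yl)-4-[3-methoxy-4-(triisopropylsilyloxy)phenyl]butan-2-ol (both epimers at the benzylic silyloxy carbon)
Product: 18 (8S,10S)-8-[3-methoxy-4-(triisopropylsilyloxy)phenyl]-10-{2-[3-methoxy-4-(triisopropylsilyloxy)phenyl]ethyl}-9-oxa-1,5-dithiaspiro[5.5]undecane (the 2,6-cis oxane with a spiro 1,3-dithiane at C4)
Conditions: TsOH·H2O (0.2 equiv), CH2Cl2, 0 °C to rt
Reagents that add atoms: none
Why: Acid ionises the benzylic silyl ether (SN1, cation stabilised by the para-silyloxy group) and the free C6 hydroxyl captures it in a six-membered closure assisted by the geminal sulfur substituents at C4 (acid-catalysed intramolecular benzylic etherification of a 1-aryl-1,5-diol derivative). Because ionisation is reversible, both C2 epimers of 17 should converge on the 2,6-cis isomer, in which neither substituent is axial and 1,3-diaxial to a sulfur at C4. C6 cannot be affected because no carbonyl is present yet.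

Step 11
Reactants: 18 (8S,10S)-8-[3-methoxy-4-(triisopropylsilyloxy)phenyl]-10-{2-[3-methoxy-4-(triisopropylsilyloxy)phenyl]ethyl}-9-oxa-1,5-dithiaspiro[5.5]undecane
Product: 19 (2S,6S)-2-[3-methoxy-4-(triisopropylsilyloxy)phenyl]-6-{2-[3-methoxy-4-(triisopropylsilyloxy)phenyl]ethyl}oxan-4-one
Conditions: MeI, CaCO3, MeCN/H2O (9:1), 45 °C
Reagents that add atoms: water, O
Why: Alkylative dithioketal hydrolysis: S-methylation creates a sulfonium leaving group, the thionium ion is trapped by water and CaCO3 scavenges HI. The conditions are non-oxidising and near neutral, so the arenes, the silyl ethers and the benzylic ether are left alone.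

Step 12
Reactants: 19 (2S,6S)-2-[3-methoxy-4-(triisopropylsilyloxy)phenyl]-6-{2-[3-methoxy-4-(triisopropylsilyloxy)phenyl]ethyl}oxan-4-one
Product: 20 (2S,4S,6S)-2-[3-methoxy-4-(triisopropylsilyloxy)phenyl]-6-{2-[3-methoxy-4-(triisopropylsilyloxy)phenyl]ethyl}oxan-4-ol
Conditions: LiBH(s-Bu)3, THF, −78 °C; aq NH4Cl
Reagents that add atoms: none
Why: The bulky trialkylborohydride attacks the chair oxanone, with both substituents equatorial, from the equatorial direction and gives the axial (4S) alcohol trans to the C2 and C6 groups. This is the usual outcome for 2,6-cis-disubstituted oxan-4-ones.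

Step 13
Reactants: 20 (2S,4S,6S)-2-[3-methoxy-4-(triisopropylsilyloxy)phenyl]-6-{2-[3-methoxy-4-(triisopropylsilyloxy)phenyl]ethyl}oxan-4-ol
Product: 21 (2S,4S,6S)-2-(4-hydroxy-3-methoxyphenyl)-6-[2-(4-hydroxy-3-methoxyphenyl)ethyl]oxan-4-ol
Conditions: Bu4NF, THF, 0 °C to rt; aq NH4Cl
Reagents that add atoms: none
Why: Fluoride cleaves the two aryl Si–O bonds, with phenoxide as leaving group, under conditions that do not affect the secondary alcohol or the benzylic ether.

## Compound list

1 | 1,3-dithiane | C1CSCSC1 | starting material
2 | 2-lithio-1,3-dithiane | [Li]C1SCCCS1 | intermediate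
3 | 2-(tert-butyldimethylsilyl)-1,3-dithiane | CC(C)(C)[Si](C)(C)C1SCCCS1 | intermediate
4 | vanillin (4-hydroxy-3-methoxybenzaldehyde) | COc1cc(C=O)ccc1O | starting material
5 | 3-methoxy-4-(triisopropylsilyloxy)benzaldehyde | COc1cc(C=O)ccc1O[Si](C(C)C)(C(C)C)C(C)C | intermediate
6 | rac-2-[3-methoxy-4-(triisopropylsilyloxy)phenyl]oxirane | COc1cc(C2CO2)ccc1O[Si](C(C)C)(C(C)C)C(C)C | intermediate
7 | eugenol (2-methoxy-4-(prop-2-en-1-yl)phenol) | C=CCc1ccc(O)c(OC)c1 | starting material
8 | triisopropyl[2-methoxy-4-(prop-2-en-1-yl)phenoxy]silane | C=CCc1ccc(O[Si](C(C)C)(C(C)C)C(C)C)c(OC)c1 | intermediate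
9 | 9-{3-[3-methoxy-4-(triisopropylsilyloxy)phenyl]propyl}-9-borabicyclo[3.3.1]nonane | COc1cc(CCCB2C3CCCC2CCC3)ccc1O[Si](C(C)C)(C(C)C)C(C)C | intermediate
10 | 3-[3-methoxy-4-(triisopropylsilyloxy)phenyl]propan-1-ol | COc1cc(CCCO)ccc1O[Si](C(C)C)(C(C)C)C(C)C | intermediate
11 | 3-[3-methoxy-4-(triisopropylsilyloxy)phenyl]propanal | COc1cc(CCC=O)ccc1O[Si](C(C)C)(C(C)C)C(C)C | intermediate
12 | rac-2-{2-[3-methoxy-4-(triisopropylsilyloxy)phenyl]ethyl}oxirane | COc1cc(CCC2CO2)ccc1O[Si](C(C)C)(C(C)C)C(C)C | intermediate
13 | (2S)-2-{2-[3-methoxy-4-(triisopropylsilyloxy)phenyl]ethyl}oxirane | COc1cc(CC[C@H]2CO2)ccc1O[Si](C(C)C)(C(C)C)C(C)C | intermediate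
14 | 2-(tert-butyldimethylsilyl)-2-lithio-1,3-dithiane | CC(C)(C)[Si](C)(C)C1([Li])SCCCS1 | intermediate
15 | lithium 2-[2-(tert-butyldimethylsilyl)-1,3-dithian-2-yl]-1-[3-methoxy-4-(triisopropylsilyloxy)phenyl]ethan-1-olate (racemic) | COc1cc(C(O[Li])CC2([Si](C)(C)C(C)(C)C)SCCCS2)ccc1O[Si](C(C)C)(C(C)C)C(C)C | intermediate
16 | 2-{2-(tert-butyldimethylsilyloxy)-2-[3-methoxy-4-(triisopropylsilyloxy)phenyl]ethyl}-2-lithio-1,3-dithiane (racemic) | COc1cc(C(CC2([Li])SCCCS2)O[Si](C)(C)C(C)(C)C)ccc1O[Si](C(C)C)(C(C)C)C(C)C | intermediate
17 | (2S)-1-(2-{2-(tert-butyldimethylsilyloxy)-2-[3-methoxy-4-(triisopropylsilyloxy)phenyl]ethyl}-1,3-dithian-2-yl)-4-[3-methoxy-4-(triisopropylsilyloxy)phenyl]butan-2-ol, both epimers at the benzylic silyloxy carbon | COc1cc(CC[C@H](O)CC2(CC(O[Si](C)(C)C(C)(C)C)c3ccc(O[Si](C(C)C)(C(C)C)C(C)C)c(OC)c3)SCCCS2)ccc1O[Si](C(C)C)(C(C)C)C(C)C | intermediate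
18 | (8S,10S)-8-[3-methoxy-4-(triisopropylsilyloxy)phenyl]-10-{2-[3-methoxy-4-(triisopropylsilyloxy)phenyl]ethyl}-9-oxa-1,5-dithiaspiro[5.5]undecane (2,6-cis oxane, spiro 1,3-dithiane at C4) | COc1cc(CC[C@H]2CC3(C[C@@H](c4ccc(O[Si](C(C)C)(C(C)C)C(C)C)c(OC)c4)O2)SCCCS3)ccc1O[Si](C(C)C)(C(C)C)C(C)C | intermediate
19 | (2S,6S)-2-[3-methoxy-4-(triisopropylsilyloxy)phenyl]-6-{2-[3-methoxy-4-(triisopropylsilyloxy)phenyl]ethyl}oxan-4-one | COc1cc(CC[C@H]2CC(=O)C[C@@H](c3ccc(O[Si](C(C)C)(C(C)C)C(C)C)c(OC)c3)O2)ccc1O[Si](C(C)C)(C(C)C)C(C)C | intermediate
20 | (2S,4S,6S)-2-[3-methoxy-4-(triisopropylsilyloxy)phenyl]-6-{2-[3-methoxy-4-(triisopropylsilyloxy)phenyl]ethyl}oxan-4-ol | COc1cc(CC[C@H]2C[C@H](O)C[C@@H](c3ccc(O[Si](C(C)C)(C(C)C)C(C)C)c(OC)c3)O2)ccc1O[Si](C(C)C)(C(C)C)C(C)C | intermediate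
21 | (2S,4S,6S)-2-(4-hydroxy-3-methoxyphenyl)-6-[2-(4-hydroxy-3-methoxyphenyl)ethyl]oxan-4-ol | COc1cc(CC[C@H]2C[C@H](O)C[C@@H](c3ccc(O)c(OC)c3)O2)ccc1O | target

## Step count and least certain steps

Total step count: 13. Longest linear sequence: 10 steps (eugenol 7 to 21, steps 4 to 13).

**Step 9 (key step).** The most likely failure is loss of regiocontrol in the first opening. The electron-rich aryl oxirane 6 can be attacked at its benzylic carbon or isomerise to an arylacetaldehyde under lithium-ion activation, and premature silyl migration would let the relay consume 6 twice. The fallback sets out from 3, leaves 6 out and comes back at 17 through the same alkoxide 15, now made by carbonyl addition. Lithiated 3 is treated with ethylene oxide in Et2O and protonated cold to give 2-[2-(tert-butyldimethylsilyl)-1,3-dithian-2-yl]ethan-1-ol F1. Oxidation with SO3·pyridine, DMSO and Et3N gives 2-[2-(tert-butyldimethylsilyl)-1,3-dithian-2-yl]acetaldehyde F2. Commercial 4-bromo-2-methoxyphenol is silylated with TIPSCl to (4-bromo-2-methoxyphenoxy)triisopropylsilane F3. Bromine–lithium exchange with t-BuLi in Et2O at −78 °C gives [3-methoxy-4-(triisopropylsilyloxy)phenyl]lithium F4, which adds to F2 to give 15. HMPA and 13 are then added as in step 9, so the silyl migration and the second epoxide opening are unchanged and the sequence returns to 17.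

**Step 10.** The most likely failure is proton loss from the benzylic cation to a styrenyl dithiane instead of ring closure, or incomplete equilibration that leaves some 2,6-trans isomer. The fallback sets out from 17 and comes back at 19, closing the ring at the ketone level. Hydrolysis of 17 with MeI and CaCO3 gives (5S)-1-(tert-butyldimethylsilyloxy)-5-hydroxy-1,7-bis[3-methoxy-4-(triisopropylsilyloxy)phenyl]heptan-3-one F5. Acid (TsOH·H2O or a sulfonic acid resin in CH2Cl2) removes silanol to give the enone (1E,5S)-5-hydroxy-1,7-bis[3-methoxy-4-(triisopropylsilyloxy)phenyl]hept-1-en-3-one F6. Reversible 6-endo oxa-Michael addition of the C6 hydroxyl closes F6 to the cis oxanone 19. This order is not the first choice because it relies on benzylic C–O cleavage outrunning dehydration at C6.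

**Step 11.** The most likely failure is slow S-methylation of the hindered spiro dithioketal and, on forcing, retro-oxa-Michael opening of the β-alkoxy ketone as it forms. The fallback sets out from 18 and comes back at 19 with activation by oxidation instead of alkylation. One equivalent of mCPBA at −78 °C gives the monosulfoxide (8S,10S)-8-[3-methoxy-4-(triisopropylsilyloxy)phenyl]-10-{2-[3-methoxy-4-(triisopropylsilyloxy)phenyl]ethyl}-9-oxa-1,5-dithiaspiro[5.5]undecane 1-oxide F7. Dithioketal monoxides are hydrolysed by dilute aqueous acid in THF far more readily than the parent, which should give 19.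

**Step 3.** The most likely failure is sluggish ylide addition to the electron-rich aldehyde together with loss of 6 by benzylic ring opening during isolation. The fallback sets out from 5 and comes back at 6. Wittig methylenation (Ph3PCH3Br, KHMDS, THF) gives triisopropyl(4-ethenyl-2-methoxyphenoxy)silane F8. Epoxidation with dimethyldioxirane in acetone, a neutral oxidant with a volatile by-product, gives 6, which is used without chromatography.

**Step 12.** The most likely failure is incomplete facial selectivity, giving some equatorial alcohol. The fallback sets out from 19 and comes back at 20. NaBH4 in MeOH attacks axially and gives (2S,4R,6S)-2-[3-methoxy-4-(triisopropylsilyloxy)phenyl]-6-{2-[3-methoxy-4-(triisopropylsilyloxy)phenyl]ethyl}oxan-4-ol F9. Mitsunobu inversion (4-nitrobenzoic acid, Ph3P, DIAD) gives (2S,4S,6S)-2-[3-methoxy-4-(triisopropylsilyloxy)phenyl]-6-{2-[3-methoxy-4-(triisopropylsilyloxy)phenyl]ethyl}oxan-4-yl 4-nitrobenzoate F10. Methanolysis with K2CO3 in MeOH gives 20.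

## Further compounds

F1 | step 9 | 2-[2-(tert-butyldimethylsilyl)-1,3-dithian-2-yl]ethan-1-ol | CC(C)(C)[Si](C)(C)C1(CCO)SCCCS1
F2 | step 9 | 2-[2-(tert-butyldimethylsilyl)-1,3-dithian-2-yl]acetaldehyde | CC(C)(C)[Si](C)(C)C1(CC=O)SCCCS1
F3 | step 9 | (4-bromo-2-methoxyphenoxy)triisopropylsilane | COc1cc(Br)ccc1O[Si](C(C)C)(C(C)C)C(C)C
F4 | step 9 | [3-methoxy-4-(triisopropylsilyloxy)phenyl]lithium | COc1cc([Li])ccc1O[Si](C(C)C)(C(C)C)C(C)C
F5 | step 10 | (5S)-1-(tert-butyldimethylsilyloxy)-5-hydroxy-1,7-bis[3-methoxy-4-(triisopropylsilyloxy)phenyl]heptan-3-one (both C1 epimers) | COc1cc(CC[C@H](O)CC(=O)CC(O[Si](C)(C)C(C)(C)C)c2ccc(O[Si](C(C)C)(C(C)C)C(C)C)c(OC)c2)ccc1O[Si](C(C)C)(C(C)C)C(C)C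
F6 | step 10 | (1E,5S)-5-hydroxy-1,7-bis[3-methoxy-4-(triisopropylsilyloxy)phenyl]hept-1-en-3-one | COc1cc(CC[C@H](O)CC(=O)/C=C/c2ccc(O[Si](C(C)C)(C(C)C)C(C)C)c(OC)c2)ccc1O[Si](C(C)C)(C(C)C)C(C)C
F7 | step 11 | (8S,10S)-8-[3-methoxy-4-(triisopropylsilyloxy)phenyl]-10-{2-[3-methoxy-4-(triisopropylsilyloxy)phenyl]ethyl}-9-oxa-1,5-dithiaspiro[5.5]undecane 1-oxide (mixture at sulfur) | COc1cc(CC[C@H]2CC3(C[C@@H](c4ccc(O[Si](C(C)C)(C(C)C)C(C)C)c(OC)c4)O2)SCCCS3=O)ccc1O[Si](C(C)C)(C(C)C)C(C)C
F8 | step 3 | triisopropyl(4-ethenyl-2-methoxyphenoxy)silane | C=Cc1ccc(O[Si](C(C)C)(C(C)C)C(C)C)c(OC)c1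
F9 | step 12 | (2S,4R,6S)-2-[3-methoxy-4-(triisopropylsilyloxy)phenyl]-6-{2-[3-methoxy-4-(triisopropylsilyloxy)phenyl]ethyl}oxan-4-ol | COc1cc(CC[C@H]2C[C@@H](O)C[C@@H](c3ccc(O[Si](C(C)C)(C(C)C)C(C)C)c(OC)c3)O2)ccc1O[Si](C(C)C)(C(C)C)C(C)C
F10 | step 12 | (2S,4S,6S)-2-[3-methoxy-4-(triisopropylsilyloxy)phenyl]-6-{2-[3-methoxy-4-(triisopropylsilyloxy)phenyl]ethyl}oxan-4-yl 4-nitrobenzoate | COc1cc(CC[C@H]2C[C@H](OC(=O)c3ccc(cc3)[N+](=O)[O-])C[C@@H](c4ccc(O[Si](C(C)C)(C(C)C)C(C)C)c(OC)c4)O2)ccc1O[Si](C(C)C)(C(C)C)C(C)C
A1 | alternative 1 | (1S,3S)-3-(tert-butyldimethylsilyloxy)-1,7-bis[4-(tert-butyldimethylsilyloxy)-3-methoxyphenyl]hept-6-yn-1-ol | COc1cc(C#CCC[C@H](O[Si](C)(C)C(C)(C)C)C[C@H](O)c2ccc(O[Si](C)(C)C(C)(C)C)c(OC)c2)ccc1O[Si](C)(C)C(C)(C)C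
A2 | alternative 1 | (2S,4S,6R)-4-(tert-butyldimethylsilyloxy)-2-[4-(tert-butyldimethylsilyloxy)-3-methoxyphenyl]-6-{(E)-2-[4-(tert-butyldimethylsilyloxy)-3-methoxyphenyl]ethenyl}oxane | COc1cc(/C=C/[C@H]2C[C@H](O[Si](C)(C)C(C)(C)C)C[C@@H](c3ccc(O[Si](C)(C)C(C)(C)C)c(OC)c3)O2)ccc1O[Si](C)(C)C(C)(C)C
A3 | alternative 2 | 3-[4-(tert-butyldimethylsilyloxy)-3-methoxyphenyl]propanal | COc1cc(CCC=O)ccc1O[Si](C)(C)C(C)(C)C
A4 | alternative 2 | tert-butyl{2-methoxy-4-[(1E)-3-(triethylsilyloxy)buta-1,3-dien-1-yl]phenoxy}dimethylsilane | COc1cc(/C=C/C(=C)O[Si](CC)(CC)CC)ccc1O[Si](C)(C)C(C)(C)C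
A5 | alternative 2 | (2S,6S)-6-[4-(tert-butyldimethylsilyloxy)-3-methoxyphenyl]-2-{2-[4-(tert-butyldimethylsilyloxy)-3-methoxyphenyl]ethyl}-4-(triethylsilyloxy)-3,6-dihydro-2H-pyran | COc1cc(CC[C@H]2CC(O[Si](CC)(CC)CC)=C[C@@H](c3ccc(O[Si](C)(C)C(C)(C)C)c(OC)c3)O2)ccc1O[Si](C)(C)C(C)(C)C
A6 | alternative 3 | (4S)-4-{[4-(tert-butyldimethylsilyloxy)-3-methoxyphenyl]methoxy}-6-[3-methoxy-4-(pivaloyloxy)phenyl]hex-1-en-2-yl acetate | COc1cc(CC[C@H](OCc2ccc(O[Si](C)(C)C(C)(C)C)c(OC)c2)CC(=C)OC(C)=O)ccc1OC(=O)C(C)(C)C
A7 | alternative 3 | (2S,6S)-2-[4-(tert-butyldimethylsilyloxy)-3-methoxyphenyl]-6-{2-[3-methoxy-4-(pivaloyloxy)phenyl]ethyl}oxan-4-one | COc1cc(CC[C@H]2CC(=O)C[C@@H](c3ccc(O[Si](C)(C)C(C)(C)C)c(OC)c3)O2)ccc1OC(=O)C(C)(C)C
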